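**Retrosynthetic overview**

1. Dihydrotetrachlorizine 12 is traced back, by loss of a tert-butoxycarbonyl group, to β-keto ester 10, which already holds the complete skeleton.
2. Key disconnection: the bond between the aryl ketone carbon and benzene carbon C3 is cut (and, with the same reagent, the chain CH–C(=O) bond) and the benzene ring is unfolded, so that 10 comes in one operation from 4-pyranone ester 4 and two equivalents of one acyl donor 7.
3. Enabling feature: around the benzene ring (C1 chain, C2–OH, C3–acyl, C4–H, C5–H, C6–OH) the pyrrolyl C=O, C2–O and C6–O are 1,3,5-related and C4/C5 carry only hydrogen, so the ring plus its ketone is a folded 1,3,5,7-tetracarbonyl chain. Its 3,5,7-part is stored in the 4-pyranone ring of maltol (the 2-methyl carbon becomes C3, pyranone C6 becomes C4, the ring oxygen is expelled), and both ketones are 4,5-dichloropyrrol-2-yl ketones, so one reagent serves twice.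
4. Ester 4 comes from maltol triflate 2 and zinc homoenolate 3 by Negishi coupling; donor 7 comes from trichloromethyl ketone 5 by amidation and N-sulfonylation.
5. Ring order: both pyrrole rings and the pyranone ring are bought; the benzene ring is the only ring formed, in step 5, from the pyranone ring.

Key step: step 5

Assumption: the zinc reagent 3 (THF solution) and the trichloromethyl ketone 5 are treated as purchasable catalogue reagents.

**Route**

Step 1
Reactants: 1 maltol (3-hydroxy-2-methyl-4H-pyran-4-one)
Product: 2 2-methyl-4-oxo-4H-pyran-3-yl trifluoromethanesulfonate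
Conditions: Tf2O, pyridine, CH2Cl2, –20 → 0 °C
Reagents that add atoms: trifluoromethanesulfonic anhydride, O=S(=O)(OS(=O)(=O)C(F)(F)F)C(F)(F)F
Why: O-sulfonylation of the acidic enolic 3-hydroxyl of maltol should give the enol triflate cleanly, since no other nucleophilic site is present.

Step 2
Reactants: 2 2-methyl-4-oxo-4H-pyran-3-yl trifluoromethanesulfonate; 3 (3-tert-butoxy-3-oxopropyl)zinc bromide
Product: 4 tert-butyl 3-(2-methyl-4-oxo-4H-pyran-3-yl)propanoate
Conditions: Pd(OAc)2 (3 mol %), SPhos (6 mol %), THF, 40 °C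
Reagents that add atoms: none
Why: Negishi sp2–sp3 cross-coupling, in which zerovalent palladium inserts into the electron-poor enol triflate, the ester-stabilised primary alkylzinc transmetalates and reductive elimination outruns β-hydride elimination; the pyranone carbonyl and the tert-butyl ester are inert to the organozinc.

Step 3
Reactants: 5 2,2,2-trichloro-1-(4,5-dichloro-1H-pyrrol-2-yl)ethan-1-one
Product: 6 4,5-dichloro-N-methoxy-N-methyl-1H-pyrrole-2-carboxamide
Conditions: MeNH(OMe)·HCl, Et3N, MeCN, 23 → 50 °C
Reagents that add atoms: N,O-dimethylhydroxylamine hydrochloride, CNOC.Cl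
Why: haloform-type acyl substitution, in which the amine adds to the trichloromethyl ketone and trichloromethanide leaves as chloroform, the standard amidation of 2-(trichloroacetyl)pyrroles.

Step 4
Reactants: 6 4,5-dichloro-N-methoxy-N-methyl-1H-pyrrole-2-carboxamide
Product: 7 4,5-dichloro-N-methoxy-N-methyl-1-(4-methylbenzenesulfonyl)-1H-pyrrole-2-carboxamide
Conditions: NaH, THF, 0 °C; TsCl, 0 → 23 °C
Reagents that add atoms: 4-methylbenzenesulfonyl chloride, Cc1ccc(cc1)S(=O)(=O)Cl
Why: N-sulfonylation of the sodium pyrrolide, the only acidic site, removes the N–H that would quench a carbanion and keeps the amide electrophilic, while the sulfonyl group stays cleavable by hydroxide.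

Step 5
Reactants: 4 tert-butyl 3-(2-methyl-4-oxo-4H-pyran-3-yl)propanoate; 7 4,5-dichloro-N-methoxy-N-methyl-1-(4-methylbenzenesulfonyl)-1H-pyrrole-2-carboxamide (2.2 equiv)
Product: 10 tert-butyl 2-(4,5-dichloro-1H-pyrrole-2-carbonyl)-3-[3-(4,5-dichloro-1H-pyrrole-2-carbonyl)-2,6-dihydroxyphenyl]propanoate (racemic), via doubly acylated pyranone 8 (not isolated), via open-chain tetraketo aldehyde 9 (not isolated)
Conditions: LiN(iPr)2 (2.1 equiv), THF, –78 °C (4 added to the base); 7, –78 → 0 °C; 2 M aq. KOH, 0 → 45 °C; then 1 M HCl to pH 4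
Reagents that add atoms: none
Why: LiN(iPr)2 removes the vinylogous proton of the 2-methyl group and the ester α-proton of 4 (inverse addition, so that the tert-butyl ester is an enolate before it can suffer Dieckmann attack), and both carbanions are C-acylated by 7 in Claisen-type additions that stop at the chelated tetrahedral N-methoxy-N-methylamide adducts, which excludes O-acylation and over-addition and forms the bond between the future aryl ketone carbon and the future benzene carbon C3. Aqueous KOH then releases bis-ketone 8, cleaves both N-sulfonyl groups at sulfur and adds to the unsubstituted pyranone C6, so that the ring opens to polyketone 9 with C6 at the aldehyde level. The benzene ring is closed by an intramolecular aldol condensation, 6-(enolexo)-exo-trig, of the methylene between the pyrrolyl ketone and the former pyranone C2 carbonyl onto that aldehyde carbon, followed by dehydration and enolisation, so the overall change from pyranone to resorcinol is an isomerisation. The closest known reaction types are the lateral acylation of 2-methyl-4-pyranone carbanions and the biomimetic base-induced conversion of 2-(acylmethyl)-4-pyranones (masked 3,5,7-triketones) into acylresorcinols. No stereocentre of the target is involved; the α-carbon of the β-keto ester is formed racemic and is removed as a stereocentre in step 6. The step needs site selectivity (lateral CH2 and ester α-carbon only) and one mode of ring closure, which are secured by the blocked C3 of the pyranone, by the aldehyde being far more electrophilic than the pyrrolyl ketones, and by the β-keto ester resting as its enolate so that the chain ketone is not attacked.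

Step 6
Reactants: 10 tert-butyl 2-(4,5-dichloro-1H-pyrrole-2-carbonyl)-3-[3-(4,5-dichloro-1H-pyrrole-2-carbonyl)-2,6-dihydroxyphenyl]propanoate
Product: 12 dihydrotetrachlorizine, via beta-keto acid 11 (not isolated)
Conditions: CF3CO2H, anisole, CH2Cl2, 23 °C; then THF/1 M aq. HCl, 50 °C
Reagents that add atoms: none
Why: acidolysis of the tert-butyl ester (loss of 2-methylpropene, anisole as cation trap) gives a β-keto acid that should decarboxylate on gentle warming through the six-membered cyclic transition state, and the aqueous acid also reopens any cyclic hemiketal or enol ether formed between the chain ketone and a flanking phenol.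

**Compound list**

1 | maltol (3-hydroxy-2-methyl-4H-pyran-4-one) | Cc1occc(=O)c1O | starting material
2 | 2-methyl-4-oxo-4H-pyran-3-yl trifluoromethanesulfonate | Cc1occc(=O)c1OS(=O)(=O)C(F)(F)F | intermediate
3 | (3-tert-butoxy-3-oxopropyl)zinc bromide | CC(C)(C)OC(=O)CC[Zn]Br | starting material
4 | tert-butyl 3-(2-methyl-4-oxo-4H-pyran-3-yl)propanoate | Cc1occc(=O)c1CCC(=O)OC(C)(C)C | intermediate
5 | 2,2,2-trichloro-1-(4,5-dichloro-1H-pyrrol-2-yl)ethan-1-one | O=C(c1cc(Cl)c(Cl)[nH]1)C(Cl)(Cl)Cl | starting material
6 | 4,5-dichloro-N-methoxy-N-methyl-1H-pyrrole-2-carboxamide | CON(C)C(=O)c1cc(Cl)c(Cl)[nH]1 | intermediate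
7 | 4,5-dichloro-N-methoxy-N-methyl-1-(4-methylbenzenesulfonyl)-1H-pyrrole-2-carboxamide | CON(C)C(=O)c1cc(Cl)c(Cl)n1S(=O)(=O)c1ccc(C)cc1 | intermediate
8 | tert-butyl 2-[4,5-dichloro-1-(4-methylbenzenesulfonyl)-1H-pyrrole-2-carbonyl]-3-[2-{2-[4,5-dichloro-1-(4-methylbenzenesulfonyl)-1H-pyrrol-2-yl]-2-oxoethyl}-4-oxo-4H-pyran-3-yl]propanoate (racemic) | CC(C)(C)OC(=O)C(Cc1c(CC(=O)c2cc(Cl)c(Cl)n2S(=O)(=O)c2ccc(C)cc2)occc1=O)C(=O)c1cc(Cl)c(Cl)n1S(=O)(=O)c1ccc(C)cc1 | intermediate (not isolated)
9 | tert-butyl 2-(4,5-dichloro-1H-pyrrole-2-carbonyl)-4-[3-(4,5-dichloro-1H-pyrrol-2-yl)-3-oxopropanoyl]-5,7-dioxoheptanoate (mixture of stereoisomers and enol forms) | CC(C)(C)OC(=O)C(CC(C(=O)CC=O)C(=O)CC(=O)c1cc(Cl)c(Cl)[nH]1)C(=O)c1cc(Cl)c(Cl)[nH]1 | intermediate (not isolated)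
10 | tert-butyl 2-(4,5-dichloro-1H-pyrrole-2-carbonyl)-3-[3-(4,5-dichloro-1H-pyrrole-2-carbonyl)-2,6-dihydroxyphenyl]propanoate (racemic) | CC(C)(C)OC(=O)C(Cc1c(O)ccc(C(=O)c2cc(Cl)c(Cl)[nH]2)c1O)C(=O)c1cc(Cl)c(Cl)[nH]1 | intermediate
11 | 2-(4,5-dichloro-1H-pyrrole-2-carbonyl)-3-[3-(4,5-dichloro-1H-pyrrole-2-carbonyl)-2,6-dihydroxyphenyl]propanoic acid (racemic) | OC(=O)C(Cc1c(O)ccc(C(=O)c2cc(Cl)c(Cl)[nH]2)c1O)C(=O)c1cc(Cl)c(Cl)[nH]1 | intermediate (not isolated)
12 | dihydrotetrachlorizine, 1-(4,5-dichloro-1H-pyrrol-2-yl)-3-[3-(4,5-dichloro-1H-pyrrole-2-carbonyl)-2,6-dihydroxyphenyl]propan-1-one (no stereocentre) | O=C(CCc1c(O)ccc(C(=O)c2cc(Cl)c(Cl)[nH]2)c1O)c1cc(Cl)c(Cl)[nH]1 | target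

**Step count**

Total steps: 6. Longest linear sequence: 4 steps (1 → 2 → 4 → 10 → 12, or equally 5 → 6 → 7 → 10 → 12).

**Steps most likely to fail**

Step 5. Several processes could erode the one-pot sequence:
- incomplete acylation of the hindered, α-substituted ester enolate;
- transfer of a sulfonyl group from nitrogen to a carbanion;
- slow hydroxide opening of the pyranone once its side-chain methylene is enolised;
- fragmentation of the open-chain polyketone by retro-Claisen or retro-Michael cleavage before ring closure;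
- a competing aldol of the β-keto ester carbon onto the aldehyde.

The fallback gives up the pyranone and forms the same aryl–acyl bond by Friedel–Crafts acylation of a symmetric arene. It sets out from 6 and comes back to the route at 12. Amide 6 with MeMgBr (3 equiv, THF, 0 °C) should give 1-(4,5-dichloro-1H-pyrrol-2-yl)ethan-1-one F1. Claisen–Schmidt condensation with commercial 2,6-dimethoxybenzaldehyde (KOH, EtOH) should give (E)-1-(4,5-dichloro-1H-pyrrol-2-yl)-3-(2,6-dimethoxyphenyl)prop-2-en-1-one F2. Hydrogenation of the C=C bond (H2, RhCl(PPh3)3, which spares C–Cl) should give 1-(4,5-dichloro-1H-pyrrol-2-yl)-3-(2,6-dimethoxyphenyl)propan-1-one F3. Acylation with 4,5-dichloro-1H-pyrrole-2-carbonyl chloride F4 (from the commercial acid and (COCl)2) and AlCl3 in CH2Cl2 should occur at ring position 3, because positions 3 and 5 of the symmetric arene are equivalent and are the only ones ortho/para to the methoxy groups; this gives 1-(4,5-dichloro-1H-pyrrol-2-yl)-3-[3-(4,5-dichloro-1H-pyrrole-2-carbonyl)-2,6-dimethoxyphenyl]propan-1-one F5. BBr3 in CH2Cl2 should then cleave both methyl ethers to give 12.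

Step 2. The alkylpalladium intermediate may undergo β-hydride elimination, or the triflate may be reduced, instead of coupling. The fallback sets out from 2 and comes back at 4. A Heck reaction of 2 with tert-butyl acrylate (Pd(OAc)2, P(o-tolyl)3, Et3N, DMF, 80 °C) should give tert-butyl (E)-3-(2-methyl-4-oxo-4H-pyran-3-yl)prop-2-enoate F6. Hydrogenation of its side-chain C=C bond (H2, RhCl(PPh3)3), which leaves the pyranone ring untouched, should give 4.

Step 4. Sulfonylation of a nitrogen flanked by chlorine and the amide may be slow, and the product may lose the sulfonyl group on handling. The fallback drops N-protection. It sets out from 6 and comes back at 9. Amide 6 is N-lithiated with LiN(SiMe3)2 (1 equiv per amide) and the lithium pyrrolide is added to the dianion of 4 (–78 → 23 °C). Aqueous KOH should then release tert-butyl 2-(4,5-dichloro-1H-pyrrole-2-carbonyl)-3-{2-[2-(4,5-dichloro-1H-pyrrol-2-yl)-2-oxoethyl]-4-oxo-4H-pyran-3-yl}propanoate F7 (not isolated), which opens to 9 and closes to 10 as in step 5.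

**Further compounds**

F1 | step 5 | 1-(4,5-dichloro-1H-pyrrol-2-yl)ethan-1-one | CC(=O)c1cc(Cl)c(Cl)[nH]1
F2 | step 5 | (E)-1-(4,5-dichloro-1H-pyrrol-2-yl)-3-(2,6-dimethoxyphenyl)prop-2-en-1-one | COc1cccc(OC)c1/C=C/C(=O)c1cc(Cl)c(Cl)[nH]1
F3 | step 5 | 1-(4,5-dichloro-1H-pyrrol-2-yl)-3-(2,6-dimethoxyphenyl)propan-1-one | COc1cccc(OC)c1CCC(=O)c1cc(Cl)c(Cl)[nH]1
F4 | step 5 | 4,5-dichloro-1H-pyrrole-2-carbonyl chloride | O=C(Cl)c1cc(Cl)c(Cl)[nH]1
F5 | step 5 | 1-(4,5-dichloro-1H-pyrrol-2-yl)-3-[3-(4,5-dichloro-1H-pyrrole-2-carbonyl)-2,6-dimethoxyphenyl]propan-1-one | COc1ccc(C(=O)c2cc(Cl)c(Cl)[nH]2)c(OC)c1CCC(=O)c1cc(Cl)c(Cl)[nH]1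
F6 | step 2 | tert-butyl (E)-3-(2-methyl-4-oxo-4H-pyran-3-yl)prop-2-enoate | Cc1occc(=O)c1/C=C/C(=O)OC(C)(C)C
F7 | step 4 | tert-butyl 2-(4,5-dichloro-1H-pyrrole-2-carbonyl)-3-{2-[2-(4,5-dichloro-1H-pyrrol-2-yl)-2-oxoethyl]-4-oxo-4H-pyran-3-yl}propanoate | CC(C)(C)OC(=O)C(Cc1c(CC(=O)c2cc(Cl)c(Cl)[nH]2)occc1=O)C(=O)c1cc(Cl)c(Cl)[nH]1
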